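## Retrosynthetic overview

- Last C–C bond: the ketone bond C3–C(=O)Ar. An aroyl radical from a salicylic-acid "left half" adds across a dihydropyran 1,3-diene "right half" in a photoredox anti-hydroacylation that sets C3 and C4. Global desilylation follows.
- Right half: (S)-2-alkyl-2,3-dihydropyran-4-one, then trans aryl-cuprate addition with enol-triflate trapping (sets C2 from C6), then Heck coupling to the 4-styryl diene.
- Left half: aromatic Claisen rearrangement (O→C, 1,3-chirality transfer) of an aryl allyl ether. The ether comes from Mitsunobu inversion of a syn-1,3-diol, itself made by Heck coupling and Narasaka–Prasad reduction.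
- Both halves come from one β-hydroxy vinyl ketone, made from (S)-epichlorohydrin, the only source of chirality.
- Ring order: only the oxane ring is built (Wacker-type 6-endo closure, early). All aromatic rings are bought.

Assumption: the target is taken exactly as the SMILES defines it, (2R,3R,4S,6S) in the oxane (2-aryl trans to the mutually cis 3-acyl, 4-styryl and 6-alkyl groups) and (1R,5S) in the side chain; compounds 1, 10 and 15 are treated as catalogue items.

Abbreviations: TBS = tert-butyldimethylsilyl; ArT = 4-(TBSO)phenyl. Oxane atoms keep the target numbering throughout (C2 aryl, C6 arylethyl).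

## Route

**Step 1**
Reactants: 1, tert-butyl[4-(chloromethyl)phenoxy]dimethylsilane; 2, (S)-epichlorohydrin
Product: 3, (S)-1-chloro-4-ArT-butan-2-ol
Conditions: 1, Mg, THF, rt; then 2, CuI (10 mol %), THF, −40 → 0 °C
Reagents that add atoms: none
Why: Cu-catalysed Grignard opening of the epoxide at its CH2 terminus; the bought stereocentre is not a reacting centre and is carried over as (S).

**Step 2**
Reactants: 3
Product: 4, (S)-2-[2-(ArT)ethyl]oxirane
Conditions: NaH, THF, 0 °C → rt
Reagents that add atoms: none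
Why: intramolecular Williamson SN2 closure at the CH2Cl carbon; the carbinol centre only supplies oxygen, so configuration is retained, and the non-nucleophilic base spares the aryl silyl ether.

**Step 3**
Reactants: 4; 5, methoxyallene
Product: 6, (S)-5-hydroxy-7-ArT-hept-1-en-3-one
Conditions: 5, n-BuLi, THF, −40 °C; then 4, DMPU, −40 → 0 °C; then 5 % aq. H2SO4, THF, 0 °C
Reagents that add atoms: water, O
Why: 1-lithio-1-methoxyallene is an acryloyl-anion equivalent that opens the epoxide at CH2 (SN2, stereocentre untouched); enol-ether hydrolysis then unmasks the vinyl ketone.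

**Step 4**
Reactants: 6
Product: 7, (S)-2-[2-(ArT)ethyl]-2,3-dihydro-4H-pyran-4-one
Conditions: PdCl2(MeCN)2 (10 mol %), CuCl, Na2HPO4, O2 (1 atm), DME, rt
Reagents that add atoms: none
Why: Wacker-type 6-endo oxypalladation of the enone by the β-hydroxyl, then β-hydride elimination (oxidative cyclisation of β-hydroxy enones); this closes the oxane ring without touching the stereocentre.

**Step 5**
Reactants: 7; 8, (4-bromophenoxy)(tert-butyl)dimethylsilane
Product: 9, (2R,6S)-2-ArT-6-[2-(ArT)ethyl]-5,6-dihydro-2H-pyran-4-yl trifluoromethanesulfonate (2,6-trans)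
Conditions: 8, t-BuLi, Et2O, −78 °C; CuI (0.5 equiv), −40 °C; then 7, THF, −78 °C; then Comins' reagent, −78 → 0 °C
Reagents that add atoms: Comins' reagent, FC(F)(F)S(=O)(=O)N(c1ccc(Cl)cn1)S(=O)(=O)C(F)(F)F
Why: Gilman conjugate addition with axial attack on the half-chair anti to the pseudo-equatorial C6 chain gives the 2,6-trans (2R) centre; the regiodefined C3=C4 enolate is trapped in situ as the enol triflate.

**Step 6**
Reactants: 9; 10, tert-butyldimethyl(4-vinylphenoxy)silane
Product: 11, (2R,6S)-2-ArT-6-[2-(ArT)ethyl]-4-[(E)-2-(ArT)ethenyl]-5,6-dihydro-2H-pyran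
Conditions: Pd(OAc)2 (5 mol %), PPh3, Et3N, DMF, 60 °C
Reagents that add atoms: none
Why: Mizoroki–Heck coupling of the vinyl triflate with the styrene gives the (E)-1-aryl-1,3-diene; no stereocentre is involved.

**Step 7**
Reactants: 6; 12, tert-butyl(4-iodophenoxy)dimethylsilane
Product: 13, (1E,5S)-5-hydroxy-1,7-bis(ArT)hept-1-en-3-one
Conditions: Pd(OAc)2 (5 mol %), n-Bu4NCl, NaHCO3, DMF, 50 °C
Reagents that add atoms: none
Why: Mizoroki–Heck arylation (Jeffery conditions) of the vinyl ketone is E-selective and mild enough to avoid retro-aldol or dehydration of the β-hydroxy ketone.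

**Step 8**
Reactants: 13
Product: 14, (1E,3S,5S)-1,7-bis(ArT)hept-1-ene-3,5-diol (syn)
Conditions: Et2BOMe, NaBH4, THF/MeOH 4:1, −78 °C; AcOH quench, MeOH co-evaporation
Reagents that add atoms: none
Why: Narasaka–Prasad reduction; external hydride attacks the six-membered boron chelate axially, so the bought C5 centre sets C3 as the 1,3-syn (3S) alcohol with clean 1,2-reduction of the enone.

**Step 9**
Reactants: 15, 2,4-dihydroxy-6-methoxybenzaldehyde
Product: 16, 4-(TBSO)-2-hydroxy-6-methoxybenzaldehyde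
Conditions: TBSCl (1.05 equiv), imidazole, CH2Cl2, 0 °C
Reagents that add atoms: TBSCl, CC(C)(C)[Si](C)(C)Cl
Why: selective silylation; the 2-OH is locked in a hydrogen bond to the aldehyde, so only the free, more acidic 4-OH reacts.

**Step 10**
Reactants: 16; 14
Product: 17, 2-{[(1E,3R,5S)-5-hydroxy-1,7-bis(ArT)hept-1-en-3-yl]oxy}-6-methoxy-4-(TBSO)benzaldehyde
Conditions: PPh3, DIAD, PhMe, −20 → 0 °C
Reagents that add atoms: none
Why: Mitsunobu etherification; the allylic C3 oxyphosphonium is displaced far faster than the saturated C5 one, and SN2 inversion gives the (3R) aryl ether on the only free phenol.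

**Step 11**
Reactants: 17
Product: 18, 2-hydroxy-3-[(1R,2E,5S)-5-hydroxy-1,7-bis(ArT)hept-2-en-1-yl]-6-methoxy-4-(TBSO)benzaldehyde
Conditions: PhNEt2, 160 °C, sealed tube, Ar
Reagents that add atoms: none
Why: aromatic Claisen [3,3] rearrangement through a chair with the C4 chain equatorial; suprafacial transfer of the (3R) C–O centre gives the (1R) diarylmethine and the (E)-2-alkene, and C3 is the only open ortho position.

**Step 12**
Reactants: 18
Product: 19, 2-hydroxy-3-[(1R,2E,5S)-5-hydroxy-1,7-bis(ArT)hept-2-en-1-yl]-6-methoxy-4-(TBSO)benzoic acid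
Conditions: NaClO2, NaH2PO4, 2-methyl-2-butene (excess), t-BuOH/THF/H2O, 0 °C → rt; used crude
Reagents that add atoms: sodium chlorite, [Na+].[O-]Cl=O
Why: Lindgren–Pinnick oxidation of the aldehyde; the scavenger removes HOCl so the electron-rich ring, the alkene and both stereocentres are untouched.

**Step 13**
Reactants: 19; 11 (1.5 equiv)
Product: 20, hexa-O-TBS blepharocalyxin B: [(2R,3R,4S,6S)-2-ArT-6-[2-(ArT)ethyl]-4-[(E)-2-(ArT)ethenyl]oxan-3-yl]{2-hydroxy-3-[(1R,2E,5S)-5-hydroxy-1,7-bis(ArT)hept-2-en-1-yl]-6-methoxy-4-(TBSO)phenyl}methanone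
Conditions: [Ir(dF(Me)ppy)2(dtbbpy)]PF6 (2 mol %), PPh3 (1.5 equiv), 2,4,6-collidine (1 equiv), 2,4,6-triisopropylbenzenethiol (10 mol %), PhMe/MeCN 1:1, degassed, 450 nm LEDs, rt
Reagents that add atoms: none
Why: Proposed new method: excited Ir(III) oxidises PPh3 to its radical cation, the carboxylate of 19 adds to it, and β-scission of the phosphoranyl radical releases the aroyl radical; this adds to C3 (the diene terminus remote from the aryl group) anti to the C2 aryl group, and the aryl thiol then delivers H to C4 of the aryl-stabilised allyl radical anti to the new C3 aroyl group (the classical anti radical addition across a 1-substituted cyclohexene), leaving the (E)-styryl group equatorial and cis to both the acyl group and the C6 chain, i.e. (2R,3R,4S,6S); Ir(II) reduces the thiyl radical to close the cycle; the closest known reaction is phosphine-mediated photoredox deoxygenative hydroacylation of styrenes and activated alkenes with aromatic acids, not yet shown on a cyclic 1,3-diene or with 1,2-anti diastereocontrol.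

**Step 14**
Reactants: 20
Product: 21, blepharocalyxin B
Conditions: TBAF/AcOH (1:1, 7 equiv), THF, 0 °C → rt
Reagents that add atoms: none
Why: buffered fluoride cleavage of the six aryl silyl ethers; near-neutral conditions avoid retro-oxa-Michael opening, C3 epimerisation and acid ionisation of the C2 benzylic ether.

## Compound list

1 | tert-butyl[4-(chloromethyl)phenoxy]dimethylsilane | CC(C)(C)[Si](C)(C)Oc1ccc(CCl)cc1 | starting material
2 | (S)-epichlorohydrin | ClC[C@@H]1CO1 | starting material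
3 | (S)-1-chloro-4-[4-(TBSO)phenyl]butan-2-ol | CC(C)(C)[Si](C)(C)Oc1ccc(CC[C@H](O)CCl)cc1 | intermediate
4 | (S)-2-{2-[4-(TBSO)phenyl]ethyl}oxirane | CC(C)(C)[Si](C)(C)Oc1ccc(CC[C@H]2CO2)cc1 | intermediate
5 | methoxyallene | COC=C=C | starting material
6 | (S)-5-hydroxy-7-[4-(TBSO)phenyl]hept-1-en-3-one | C=CC(=O)C[C@@H](O)CCc1ccc(O[Si](C)(C)C(C)(C)C)cc1 | intermediate
7 | (S)-2-{2-[4-(TBSO)phenyl]ethyl}-2,3-dihydro-4H-pyran-4-one | O=C1C[C@H](CCc2ccc(O[Si](C)(C)C(C)(C)C)cc2)OC=C1 | intermediate
8 | (4-bromophenoxy)(tert-butyl)dimethylsilane | CC(C)(C)[Si](C)(C)Oc1ccc(Br)cc1 | starting material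
9 | (2R,6S)-2-[4-(TBSO)phenyl]-6-{2-[4-(TBSO)phenyl]ethyl}-5,6-dihydro-2H-pyran-4-yl triflate | C1=C(OS(=O)(=O)C(F)(F)F)C[C@H](CCc2ccc(O[Si](C)(C)C(C)(C)C)cc2)O[C@H]1c1ccc(O[Si](C)(C)C(C)(C)C)cc1 | intermediate
10 | tert-butyldimethyl(4-vinylphenoxy)silane | C=Cc1ccc(O[Si](C)(C)C(C)(C)C)cc1 | starting material
11 | (2R,6S)-2-[4-(TBSO)phenyl]-6-{2-[4-(TBSO)phenyl]ethyl}-4-{(E)-2-[4-(TBSO)phenyl]ethenyl}-5,6-dihydro-2H-pyran | C1=C(/C=C/c2ccc(O[Si](C)(C)C(C)(C)C)cc2)C[C@H](CCc2ccc(O[Si](C)(C)C(C)(C)C)cc2)O[C@H]1c1ccc(O[Si](C)(C)C(C)(C)C)cc1 | intermediate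
12 | tert-butyl(4-iodophenoxy)dimethylsilane | CC(C)(C)[Si](C)(C)Oc1ccc(I)cc1 | starting material
13 | (1E,5S)-5-hydroxy-1,7-bis[4-(TBSO)phenyl]hept-1-en-3-one | O=C(/C=C/c1ccc(O[Si](C)(C)C(C)(C)C)cc1)C[C@@H](O)CCc1ccc(O[Si](C)(C)C(C)(C)C)cc1 | intermediate
14 | (1E,3S,5S)-1,7-bis[4-(TBSO)phenyl]hept-1-ene-3,5-diol | O[C@H](/C=C/c1ccc(O[Si](C)(C)C(C)(C)C)cc1)C[C@@H](O)CCc1ccc(O[Si](C)(C)C(C)(C)C)cc1 | intermediate
15 | 2,4-dihydroxy-6-methoxybenzaldehyde | COc1cc(O)cc(O)c1C=O | starting material
16 | 4-(TBSO)-2-hydroxy-6-methoxybenzaldehyde | COc1cc(O[Si](C)(C)C(C)(C)C)cc(O)c1C=O | intermediate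
17 | 2-{[(1E,3R,5S)-5-hydroxy-1,7-bis(4-TBSO-phenyl)hept-1-en-3-yl]oxy}-6-methoxy-4-(TBSO)benzaldehyde | COc1cc(O[Si](C)(C)C(C)(C)C)cc(O[C@@H](/C=C/c2ccc(O[Si](C)(C)C(C)(C)C)cc2)C[C@@H](O)CCc2ccc(O[Si](C)(C)C(C)(C)C)cc2)c1C=O | intermediate
18 | 2-hydroxy-3-[(1R,2E,5S)-5-hydroxy-1,7-bis(4-TBSO-phenyl)hept-2-en-1-yl]-6-methoxy-4-(TBSO)benzaldehyde | COc1cc(O[Si](C)(C)C(C)(C)C)c([C@H](/C=C/C[C@@H](O)CCc2ccc(O[Si](C)(C)C(C)(C)C)cc2)c2ccc(O[Si](C)(C)C(C)(C)C)cc2)c(O)c1C=O | intermediate
19 | 2-hydroxy-3-[(1R,2E,5S)-5-hydroxy-1,7-bis(4-TBSO-phenyl)hept-2-en-1-yl]-6-methoxy-4-(TBSO)benzoic acid | COc1cc(O[Si](C)(C)C(C)(C)C)c([C@H](/C=C/C[C@@H](O)CCc2ccc(O[Si](C)(C)C(C)(C)C)cc2)c2ccc(O[Si](C)(C)C(C)(C)C)cc2)c(O)c1C(=O)O | intermediate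
20 | hexa-O-TBS blepharocalyxin B | COc1cc(O[Si](C)(C)C(C)(C)C)c([C@H](/C=C/C[C@@H](O)CCc2ccc(O[Si](C)(C)C(C)(C)C)cc2)c2ccc(O[Si](C)(C)C(C)(C)C)cc2)c(O)c1C(=O)[C@@H]1[C@H](/C=C/c2ccc(O[Si](C)(C)C(C)(C)C)cc2)C[C@H](CCc2ccc(O[Si](C)(C)C(C)(C)C)cc2)O[C@H]1c1ccc(O[Si](C)(C)C(C)(C)C)cc1 | intermediate
21 | blepharocalyxin B | COc1cc(O)c([C@H](/C=C/C[C@@H](O)CCc2ccc(O)cc2)c2ccc(O)cc2)c(O)c1C(=O)[C@@H]1[C@H](/C=C/c2ccc(O)cc2)C[C@H](CCc2ccc(O)cc2)O[C@H]1c1ccc(O)cc1 | target

## Totals and risks

Total steps: 14. Longest linear sequence: 10 (steps 1, 2, 3, 7, 8, 10, 11, 12, 13, 14).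

Steps most likely to fail:

1. **Step 13 (proposed new photoredox anti-hydroacylation).**
   - Failure modes: slow addition of the hindered 2,6-disubstituted aroyl radical to an electron-rich diene; H-transfer at the benzylic terminus instead of C4, giving the deconjugated exocyclic alkene; thiyl abstraction of the weak C2–H of 11 or the diarylmethine H of 19; over-reduction of the acyl radical to aldehyde 18 (recyclable).

2. **Step 11 (aromatic Claisen with chirality transfer).**
   - Failure modes: ionisation of the electron-rich cinnamyl-type ether, giving loss of ee and [1,3] products; abnormal Claisen on prolonged heating.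
   - Fallback: copper-mediated anti-SN2′ allylic substitution. The C3 phosphate of diol 14 (3S, no inversion needed, C5-O protected) reacts with the arylcopper reagent from the 3-bromo derivative of protected 16. This is established 1,3-chirality transfer and gives the same (1R) centre.

3. **Step 10 (Mitsunobu on the unprotected syn-diol).**
   - Failure modes: competing reaction at C5–OH; SN2′ or partial SN1 at the activated allylic centre.
   - Fallback: convert 14 to its cyclic sulfate (sulfonyldiimidazole) and open it with the potassium phenoxide of 16 at the allylic C3 (SN2, inversion); mild hydrolysis of the C5 sulfate monoester then gives 17.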